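**Assumption:** the target has no stereocentre (it is achiral), so no enantiocontrol is needed; the only stereo-element on the route is the E-alkene of 13, which is removed by hydrogenation.

**Retrosynthetic overview**
1. Target 15 ⇒ bis-methyl ether 14 (global O-demethylation last) ⇒ enone 13 (C=C hydrogenation).
2. Enone 13 ⇒ intermolecular aldol (Claisen–Schmidt) condensation of aryl aldehyde 11 with 2-acetyl-4,5-dichloropyrrole 4; this is the key C–C bond (Cα–Cβ of the propanone chain).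
3. Aldehyde 11 ⇒ aryllithium from bromo-acetal 7 plus Weinreb amide 3 (aryl ketone bond); 7 comes from 2,6-dimethoxybenzaldehyde by bromination and acetalisation.
4. Both 3 and 4 come from one dichloropyrrole block: 2-(trichloroacetyl)pyrrole → SO2Cl2 → 2 → Weinreb amide 3 → MeMgBr → 4.
5. No ring is formed on the route; the benzene ring and both pyrrole rings are bought intact and only substituted.

**Route**

Step 1
Reactants: 1 2,2,2-trichloro-1-(1H-pyrrol-2-yl)ethan-1-one
Product: 2 2,2,2-trichloro-1-(4,5-dichloro-1H-pyrrol-2-yl)ethan-1-one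
Conditions: SO2Cl2 (2.2 equiv), CHCl3, 0 °C → rt, then 50 °C to completion
Reagents that add atoms: sulfuryl chloride, O=S(=O)(Cl)Cl
Why: Electrophilic aromatic chlorination; the 2-trichloroacetyl group deactivates C3, so chlorine enters at C4 and then C5.

Step 2
Reactants: 2 2,2,2-trichloro-1-(4,5-dichloro-1H-pyrrol-2-yl)ethan-1-one
Product: 3 4,5-dichloro-N-methoxy-N-methyl-1H-pyrrole-2-carboxamide
Conditions: MeNH(OMe)·HCl (1.5 equiv), Et3N (3 equiv), MeCN, 50 °C
Reagents that add atoms: N,O-dimethylhydroxylamine hydrochloride, CNOC.Cl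
Why: Haloform-type acyl substitution; the amine adds to the trichloromethyl ketone and CCl3⁻ leaves as chloroform to give the Weinreb amide.

Step 3
Reactants: 3 4,5-dichloro-N-methoxy-N-methyl-1H-pyrrole-2-carboxamide
Product: 4 1-(4,5-dichloro-1H-pyrrol-2-yl)ethan-1-one
Conditions: MeMgBr (3 equiv), THF, 0 °C → rt; then 1 M HCl
Reagents that add atoms: methylmagnesium bromide, C[Mg]Br
Why: Weinreb ketone synthesis; the first equivalent deprotonates N–H, the second adds, and the chelated tetrahedral intermediate prevents over-addition.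

Step 4
Reactants: 5 2,6-dimethoxybenzaldehyde
Product: 6 3-bromo-2,6-dimethoxybenzaldehyde
Conditions: NBS (1.05 equiv), MeCN, 0 °C → rt
Reagents that add atoms: N-bromosuccinimide, O=C1CCC(=O)N1Br
Why: Electrophilic aromatic bromination; C3 is ortho to one OMe, para to the other and meta to CHO, so one equivalent gives the single mono-bromide.

Step 5
Reactants: 6 3-bromo-2,6-dimethoxybenzaldehyde
Product: 7 2-(3-bromo-2,6-dimethoxyphenyl)-1,3-dioxolane
Conditions: HOCH2CH2OH (5 equiv), p-TsOH·H2O (5 mol %), toluene, reflux, Dean–Stark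
Reagents that add atoms: ethylene glycol, OCCO
Why: Acid-catalysed acetalisation driven by azeotropic water removal masks the aldehyde against the organolithium step.

Step 6
Reactants: 7 2-(3-bromo-2,6-dimethoxyphenyl)-1,3-dioxolane; 3 4,5-dichloro-N-methoxy-N-methyl-1H-pyrrole-2-carboxamide
Product: 11 3-(4,5-dichloro-1H-pyrrole-2-carbonyl)-2,6-dimethoxybenzaldehyde, via aryllithium 8 (not isolated), via sodium pyrrolide 9 (not isolated), via ketone acetal 10 (not isolated)
Conditions: 7 (1.3 equiv), n-BuLi (1.3 equiv), THF, −78 °C; add 9 [from 3 (1.0 equiv), NaH (1.05 equiv), THF, 0 °C]; −78 → 0 °C; then 2 M HCl, rt, 2 h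
Reagents that add atoms: water, O
Why: Bromine–lithium exchange followed by Weinreb ketone synthesis on the N-sodiated amide (so the acidic N–H does not quench the aryllithium), then acid hydrolysis of the dioxolane in the quench.

Step 7
Reactants: 11 3-(4,5-dichloro-1H-pyrrole-2-carbonyl)-2,6-dimethoxybenzaldehyde; 4 1-(4,5-dichloro-1H-pyrrol-2-yl)ethan-1-one
Product: 13 (2E)-3-[3-(4,5-dichloro-1H-pyrrole-2-carbonyl)-2,6-dimethoxyphenyl]-1-(4,5-dichloro-1H-pyrrol-2-yl)prop-2-en-1-one, via aldol adduct 12 (not isolated)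
Conditions: 4 (1.2 equiv), KOH (8 equiv), EtOH/H2O 4:1, rt → 50 °C; then 1 M HCl to pH 4
Reagents that add atoms: none
Why: Claisen–Schmidt aldol condensation between a non-enolisable aldehyde and a methyl ketone, with E1cB dehydration giving the conjugated E-enone; the racemic carbinol centre of 12 is lost on dehydration.

Step 8
Reactants: 13 (2E)-3-[3-(4,5-dichloro-1H-pyrrole-2-carbonyl)-2,6-dimethoxyphenyl]-1-(4,5-dichloro-1H-pyrrol-2-yl)prop-2-en-1-one
Product: 14 3-[3-(4,5-dichloro-1H-pyrrole-2-carbonyl)-2,6-dimethoxyphenyl]-1-(4,5-dichloro-1H-pyrrol-2-yl)propan-1-one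
Conditions: H2 (4 bar), RhCl(PPh3)3 (10 mol %), THF/t-BuOH 1:1, 45 °C
Reagents that add atoms: none
Why: Homogeneous hydrogenation with Wilkinson's catalyst saturates the enone C=C without reducing either ketone or cleaving the pyrrole C–Cl bonds.

Step 9
Reactants: 14 3-[3-(4,5-dichloro-1H-pyrrole-2-carbonyl)-2,6-dimethoxyphenyl]-1-(4,5-dichloro-1H-pyrrol-2-yl)propan-1-one
Product: 15 dihydrotetrachlorizine, 3-[3-(4,5-dichloro-1H-pyrrole-2-carbonyl)-2,6-dihydroxyphenyl]-1-(4,5-dichloro-1H-pyrrol-2-yl)propan-1-one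
Conditions: BBr3 (8 equiv), CH2Cl2, −78 °C → rt; then ice-water
Reagents that add atoms: none
Why: Lewis-acid ether cleavage (BBr3 demethylation) frees both phenols, the one ortho to the aryl ketone helped by chelation; excess reagent covers the Lewis-basic carbonyl and N–H sites.

**Compound list**
1 | 2,2,2-trichloro-1-(1H-pyrrol-2-yl)ethan-1-one, 2-(trichloroacetyl)pyrrole | O=C(c1ccc[nH]1)C(Cl)(Cl)Cl | starting material
2 | 2,2,2-trichloro-1-(4,5-dichloro-1H-pyrrol-2-yl)ethan-1-one | O=C(c1cc(Cl)c(Cl)[nH]1)C(Cl)(Cl)Cl | intermediate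
3 | 4,5-dichloro-N-methoxy-N-methyl-1H-pyrrole-2-carboxamide | CON(C)C(=O)c1cc(Cl)c(Cl)[nH]1 | intermediate
4 | 1-(4,5-dichloro-1H-pyrrol-2-yl)ethan-1-one | CC(=O)c1cc(Cl)c(Cl)[nH]1 | intermediate
5 | 2,6-dimethoxybenzaldehyde | COc1cccc(OC)c1C=O | starting material
6 | 3-bromo-2,6-dimethoxybenzaldehyde | COc1ccc(Br)c(OC)c1C=O | intermediate
7 | 2-(3-bromo-2,6-dimethoxyphenyl)-1,3-dioxolane | COc1ccc(Br)c(OC)c1C1OCCO1 | intermediate
8 | [3-(1,3-dioxolan-2-yl)-2,4-dimethoxyphenyl]lithium | [Li]c1ccc(OC)c(C2OCCO2)c1OC | intermediate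
9 | sodium 2,3-dichloro-5-[methoxy(methyl)carbamoyl]pyrrol-1-ide (N-sodium salt of 3) | CON(C)C(=O)c1cc(Cl)c(Cl)[n-]1.[Na+] | intermediate
10 | (4,5-dichloro-1H-pyrrol-2-yl)[3-(1,3-dioxolan-2-yl)-2,4-dimethoxyphenyl]methanone | COc1ccc(C(=O)c2cc(Cl)c(Cl)[nH]2)c(OC)c1C1OCCO1 | intermediate
11 | 3-(4,5-dichloro-1H-pyrrole-2-carbonyl)-2,6-dimethoxybenzaldehyde | COc1ccc(C(=O)c2cc(Cl)c(Cl)[nH]2)c(OC)c1C=O | intermediate
12 | 3-[3-(4,5-dichloro-1H-pyrrole-2-carbonyl)-2,6-dimethoxyphenyl]-1-(4,5-dichloro-1H-pyrrol-2-yl)-3-hydroxypropan-1-one (racemic) | COc1ccc(C(=O)c2cc(Cl)c(Cl)[nH]2)c(OC)c1C(O)CC(=O)c1cc(Cl)c(Cl)[nH]1 | intermediate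
13 | (2E)-3-[3-(4,5-dichloro-1H-pyrrole-2-carbonyl)-2,6-dimethoxyphenyl]-1-(4,5-dichloro-1H-pyrrol-2-yl)prop-2-en-1-one | COc1ccc(C(=O)c2cc(Cl)c(Cl)[nH]2)c(OC)c1/C=C/C(=O)c1cc(Cl)c(Cl)[nH]1 | intermediate
14 | 3-[3-(4,5-dichloro-1H-pyrrole-2-carbonyl)-2,6-dimethoxyphenyl]-1-(4,5-dichloro-1H-pyrrol-2-yl)propan-1-one | COc1ccc(C(=O)c2cc(Cl)c(Cl)[nH]2)c(OC)c1CCC(=O)c1cc(Cl)c(Cl)[nH]1 | intermediate
15 | dihydrotetrachlorizine, 3-[3-(4,5-dichloro-1H-pyrrole-2-carbonyl)-2,6-dihydroxyphenyl]-1-(4,5-dichloro-1H-pyrrol-2-yl)propan-1-one (achiral) | O=C(CCc1c(O)ccc(C(=O)c2cc(Cl)c(Cl)[nH]2)c1O)c1cc(Cl)c(Cl)[nH]1 | target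

**Totals**
Total step count: 9. Longest linear sequence: 6 steps (for example 5 → 6 → 7 → 11 → 13 → 14 → 15, steps 4, 5, 6, 7, 8, 9).

**Three steps most likely to fail, with fallbacks**

Step 7 (aldol condensation). Under KOH both partners are pyrrolide anions, so ketone 4 enolises only sluggishly, and the aldehyde is flanked by two methoxy groups. The fallback is a directed, irreversible aldol addition with a separate dehydration. It sets out from 4 and 11 and comes back at 13. Ketone 4 is treated with LDA (2.2 equiv, THF, −78 °C) to give the N,O-dianion dilithium 1-(4,5-dichloropyrrol-1-id-2-yl)ethen-1-olate F3. In a second flask aldehyde 11 is converted with NaH (1.0 equiv, THF, 0 °C) into sodium 2,3-dichloro-5-(3-formyl-2,4-dimethoxybenzoyl)pyrrol-1-ide F4, so that its N–H cannot quench the enolate. The two are combined at −78 °C and quenched with 1 M HCl. The β-hydroxy ketone 12 is now isolated and dehydrated with catalytic p-TsOH in toluene at 80 °C to give 13.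

Step 6 (aryllithium acylation). The N-sodiated Weinreb amide may be too unreactive or too insoluble for a clean addition. The fallback removes the N–H problem by protection. It sets out from 3 (with aryllithium 8 made from 7 as before) and comes back at 11. Amide 3 is alkylated with NaH and SEMCl (THF, 0 °C) to give 4,5-dichloro-N-methoxy-N-methyl-1-{[2-(trimethylsilyl)ethoxy]methyl}-1H-pyrrole-2-carboxamide F1. Aryllithium 8 (1.1 equiv, THF, −78 °C, NH4Cl quench) then gives (4,5-dichloro-1-{[2-(trimethylsilyl)ethoxy]methyl}-1H-pyrrol-2-yl)[3-(1,3-dioxolan-2-yl)-2,4-dimethoxyphenyl]methanone F2. TBAF (THF, 65 °C) removes the SEM group, and 2 M HCl then cleaves the dioxolane to give 11.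

Step 9 (global demethylation). BBr3 may stall at the methoxy group para to the aryl ketone, or the acid may cyclise a freed phenol onto the chain ketone to a chromene. The fallback splits the deprotection into a chelation-controlled Lewis-acid step and a nucleophilic step. It sets out from 14 and comes back at 15. BCl3 (3 equiv, CH2Cl2, −78 → 0 °C) cleaves only the methoxy group ortho to the aryl ketone, giving 3-[3-(4,5-dichloro-1H-pyrrole-2-carbonyl)-2-hydroxy-6-methoxyphenyl]-1-(4,5-dichloro-1H-pyrrol-2-yl)propan-1-one F5. The remaining ether is then removed by SN2 attack of sodium ethanethiolate (6 equiv, DMF, 110 °C) and acidic work-up gives 15.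

**Further compounds**
F1 | step 6 | 4,5-dichloro-N-methoxy-N-methyl-1-{[2-(trimethylsilyl)ethoxy]methyl}-1H-pyrrole-2-carboxamide | CON(C)C(=O)c1cc(Cl)c(Cl)n1COCC[Si](C)(C)C
F2 | step 6 | (4,5-dichloro-1-{[2-(trimethylsilyl)ethoxy]methyl}-1H-pyrrol-2-yl)[3-(1,3-dioxolan-2-yl)-2,4-dimethoxyphenyl]methanone | COc1ccc(C(=O)c2cc(Cl)c(Cl)n2COCC[Si](C)(C)C)c(OC)c1C1OCCO1
F3 | step 7 | dilithium 1-(4,5-dichloropyrrol-1-id-2-yl)ethen-1-olate | [Li+].[Li+].C=C([O-])c1cc(Cl)c(Cl)[n-]1
F4 | step 7 | sodium 2,3-dichloro-5-(3-formyl-2,4-dimethoxybenzoyl)pyrrol-1-ide | COc1ccc(C(=O)c2cc(Cl)c(Cl)[n-]2)c(OC)c1C=O.[Na+]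
F5 | step 9 | 3-[3-(4,5-dichloro-1H-pyrrole-2-carbonyl)-2-hydroxy-6-methoxyphenyl]-1-(4,5-dichloro-1H-pyrrol-2-yl)propan-1-one | COc1ccc(C(=O)c2cc(Cl)c(Cl)[nH]2)c(O)c1CCC(=O)c1cc(Cl)c(Cl)[nH]1
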